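**Retrosynthetic overview**

1. Labels: lactone O1, C2(=O), C3(CH3)(OH), C4, C5; side chain C1'(OCH2)–C2'=C3'(CH3)–C4' on C5. The γ-lactone is opened at O1–C2 to the triol 15 and is closed last by oxidative lactonisation; it is the only ring made, since the coumarin bicycle comes intact in 13.
2. The aryl ether O–C1' is cut to phenol 13 and the primary allylic alcohol 12 (Mitsunobu).
3. The strategy rests on the (E)-C2'=C3' alkene, whose C3' methyl and C1' are cis. This is the imprint of syn methyl–aluminium addition to the terminal alkyne of 7 (C3'–CH3) followed by capture of formaldehyde at the metalated carbon (C1'–C2').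
4. Alkyne 7: the C5 carbinol comes from catalyst-controlled propargylation of aldehyde 4; C3 comes from (R)-citramalic acid 1, whose C1 carboxyl (future C2) is carried as an acetonide-masked CH2OH.
5. Ring order: dioxolane (step 2, temporary, removed in step 7), then γ-lactone (step 8).

Key step: step 5

Remark: the facial sense of the (S)-TRIP-catalysed propargylation is assumed by analogy with aryl aldehydes and would be confirmed on 7 by Mosher ester analysis; the (R)-acid would be used if the sense were opposite. Compounds 1 and 13 are taken as purchasable.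

**Route**

Step 1
Reactants: 1 (R)-citramalic acid
Product: 2 (2R)-2-methylbutane-1,2,4-triol
Conditions: BH3·SMe2, B(OMe)3, THF, 0 °C → rt; MeOH quench, evaporation from MeOH
Reagents that add atoms: none
Why: Borane reduction of carboxylic acids takes both carboxyl groups to primary alcohols through acyloxyboranes, and the tertiary carbinol centre has no acidic hydrogen and cannot epimerise.

Step 2
Reactants: 2 (2R)-2-methylbutane-1,2,4-triol
Product: 3 2-[(4R)-2,2,4-trimethyl-1,3-dioxolan-4-yl]ethan-1-ol
Conditions: 2,2-dimethoxypropane, p-TsOH (cat.), acetone, rt; Et3N quench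
Reagents that add atoms: 2,2-dimethoxypropane, COC(C)(C)OC
Why: Isopropylidene acetal formation under thermodynamic control should close the five-membered dioxolane across the primary/tertiary 1,2-diol in preference to the six-membered 1,3-dioxane with its axial methyl group, leaving the 4-hydroxyl free.

Step 3
Reactants: 3 2-[(4R)-2,2,4-trimethyl-1,3-dioxolan-4-yl]ethan-1-ol
Product: 4 2-[(4R)-2,2,4-trimethyl-1,3-dioxolan-4-yl]acetaldehyde
Conditions: TEMPO (cat.), PhI(OAc)2, CH2Cl2, rt
Reagents that add atoms: none
Why: Oxoammonium-mediated oxidation of the primary alcohol stops at the aldehyde in dry CH2Cl2 and uses no base, so the β-alkoxy aldehyde is not exposed to elimination and the acetonide tolerates the acetic acid formed.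

Step 4
Reactants: 4 2-[(4R)-2,2,4-trimethyl-1,3-dioxolan-4-yl]acetaldehyde; 5 allenylboronic acid pinacol ester
Product: 7 (2S)-1-[(4R)-2,2,4-trimethyl-1,3-dioxolan-4-yl]pent-4-yn-2-ol, via borate ester 6 (not isolated)
Conditions: (S)-TRIP phosphoric acid [(S)-3,3'-bis(2,4,6-triisopropylphenyl)-1,1'-binaphthyl-2,2'-diyl hydrogen phosphate] (10 mol%), 4 Å MS, toluene, −20 °C; aq. NaHCO3 work-up
Reagents that add atoms: none
Why: In this chiral phosphoric acid-catalysed propargylboration the allenylboronate adds through a closed six-membered SE2' transition state with the acid bound to a boronate oxygen and the formyl hydrogen, so the catalyst sets the new C5 carbinol centre (the (S)-acid is expected to direct attack to the Si face and give the 2S alcohol, the remote quaternary centre exerting little bias), and aqueous work-up cleaves borate 6.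

Step 5
Reactants: 7 (2S)-1-[(4R)-2,2,4-trimethyl-1,3-dioxolan-4-yl]pent-4-yn-2-ol; 8 trimethylaluminium; 9 formaldehyde (used as paraformaldehyde)
Product: 12 (2E,5S)-3-methyl-6-[(4R)-2,2,4-trimethyl-1,3-dioxolan-4-yl]hex-2-ene-1,5-diol, via alkenylalane 10 (not isolated), via lithium alanate 11 (not isolated)
Conditions: Me3Al (4 equiv), Cp2ZrCl2 (0.3 equiv), CH2Cl2, 0 °C → rt; volatiles removed at rt; hexane/THF, nBuLi (2 equiv), −78 → 0 °C; (CH2O)n, rt; aq. potassium sodium tartrate
Reagents that add atoms: none
Why: Me3Al first converts the hydroxyl of 7 into its dimethylaluminium alkoxide (methane is lost), and the methylzirconocene–aluminium species formed from Cp2ZrCl2 and Me3Al then adds methyl and metal syn across the terminal alkyne, methyl to the internal carbon (C3'–CH3) and aluminium to the terminus, to give alkenylalane 10 (zirconium-catalysed carboalumination, Negishi type). nBuLi turns the alkenyl–AlMe2 unit into the more nucleophilic lithium alanate 11, which transfers its alkenyl group to formaldehyde released from paraformaldehyde with retention at the sp2 carbon and so forms C1'–C2'; this carboalumination–alanate–formaldehyde sequence is the closest known reaction type and is applied here to a homopropargylic alkoxide. No ring is closed and no stereocentre is made, the C3 and C5 centres being remote, non-epimerisable spectators. The step needs regioselectivity (methyl on the internal carbon) and syn stereospecificity, both secured by the terminal alkyne, so that C1' ends cis to the C3' methyl and trans to C4', which is the E geometry of the target. Keeping the carbometalation at or below room temperature should avoid the hydroxyl-assisted isomerisation of the alkenylalane that sets in on heating, and the acetonide keeps the tertiary carbinol and the future lactone carbonyl carbon inert to Me3Al.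

Step 6
Reactants: 12 (2E,5S)-3-methyl-6-[(4R)-2,2,4-trimethyl-1,3-dioxolan-4-yl]hex-2-ene-1,5-diol; 13 7-hydroxy-8-methoxycoumarin
Product: 14 7-{[(2E,5S)-5-hydroxy-3-methyl-6-[(4R)-2,2,4-trimethyl-1,3-dioxolan-4-yl]hex-2-en-1-yl]oxy}-8-methoxy-2H-chromen-2-one
Conditions: PPh3, DIAD, THF, 0 °C → rt
Reagents that add atoms: none
Why: In this Mitsunobu etherification the acidic 7-hydroxyl of 13 displaces the oxyphosphonium salt of the unhindered primary allylic alcohol by SN2 at C1', which is activated far faster than the secondary C5 hydroxyl, and the E geometry keeps that hydroxyl out of reach of C1' so no cyclic ether can form.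

Step 7
Reactants: 14 7-{[(2E,5S)-5-hydroxy-3-methyl-6-[(4R)-2,2,4-trimethyl-1,3-dioxolan-4-yl]hex-2-en-1-yl]oxy}-8-methoxy-2H-chromen-2-one
Product: 15 7-{[(2E,5S,7R)-5,7,8-trihydroxy-3,7-dimethyloct-2-en-1-yl]oxy}-8-methoxy-2H-chromen-2-one
Conditions: AcOH/H2O (4:1), 40 °C
Reagents that add atoms: none
Why: Acid-catalysed hydrolysis of the terminal isopropylidene acetal should proceed in dilute acetic acid without ionising the primary allylic aryl ether or opening the coumarin lactone, and no stereocentre is touched.

Step 8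
Reactants: 15 7-{[(2E,5S,7R)-5,7,8-trihydroxy-3,7-dimethyloct-2-en-1-yl]oxy}-8-methoxy-2H-chromen-2-one
Product: 18 7-{[(2E)-4-[(2S,4R)-4-hydroxy-4-methyl-5-oxooxolan-2-yl]-3-methylbut-2-en-1-yl]oxy}-8-methoxy-2H-chromen-2-one, via hydroxy aldehyde 16 (not isolated), via lactol 17 (not isolated)
Conditions: TEMPO (0.2 equiv), PhI(OAc)2 (2.5 equiv), CH2Cl2, rt
Reagents that add atoms: none
Why: In this nitroxyl-catalysed oxidative lactonisation of a 1,4-diol the oxoammonium salt oxidises the primary C2 alcohol in preference to the secondary one, aldehyde 16 is trapped by the C5 hydroxyl as the five-membered lactol 17, and a second oxidation gives the γ-lactone, while the tertiary hydroxyl cannot be oxidised and both stereocentres are carried through unchanged.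

**Compound list**

1 | (R)-citramalic acid | C[C@@](O)(CC(=O)O)C(=O)O | starting material
2 | (2R)-2-methylbutane-1,2,4-triol | C[C@@](O)(CCO)CO | intermediate
3 | 2-[(4R)-2,2,4-trimethyl-1,3-dioxolan-4-yl]ethan-1-ol | OCC[C@]1(C)COC(C)(C)O1 | intermediate
4 | 2-[(4R)-2,2,4-trimethyl-1,3-dioxolan-4-yl]acetaldehyde | O=CC[C@]1(C)COC(C)(C)O1 | intermediate
5 | allenylboronic acid pinacol ester | C=C=CB1OC(C)(C)C(C)(C)O1 | starting material
6 | borate ester: 4,4,5,5-tetramethyl-2-{[(2S)-1-[(4R)-2,2,4-trimethyl-1,3-dioxolan-4-yl]pent-4-yn-2-yl]oxy}-1,3,2-dioxaborolane | C#CC[C@H](OB1OC(C)(C)C(C)(C)O1)C[C@]1(C)COC(C)(C)O1 | intermediate (not isolated)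
7 | (2S)-1-[(4R)-2,2,4-trimethyl-1,3-dioxolan-4-yl]pent-4-yn-2-ol | C#CC[C@H](O)C[C@]1(C)COC(C)(C)O1 | intermediate
8 | trimethylaluminium | C[Al](C)C | starting material
9 | formaldehyde (used as paraformaldehyde) | C=O | starting material
10 | alkenylalane: dimethylaluminium alkoxide of (2S,4E)-5-(dimethylalumanyl)-4-methyl-1-[(4R)-2,2,4-trimethyl-1,3-dioxolan-4-yl]pent-4-en-2-ol | C[Al](C)/C=C(\C)C[C@H](O[Al](C)C)C[C@]1(C)COC(C)(C)O1 | intermediate (not isolated)
11 | lithium alanate: lithium butyl(dimethyl)alkenylaluminate derived from 10 | [Li+].CCCC[Al-](C)(C)/C=C(\C)C[C@H](O[Al](C)C)C[C@]1(C)COC(C)(C)O1 | intermediate (not isolated)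
12 | (2E,5S)-3-methyl-6-[(4R)-2,2,4-trimethyl-1,3-dioxolan-4-yl]hex-2-ene-1,5-diol | OC/C=C(\C)C[C@H](O)C[C@]1(C)COC(C)(C)O1 | intermediate
13 | 7-hydroxy-8-methoxycoumarin | COc1c(O)ccc2ccc(=O)oc12 | starting material
14 | 7-{[(2E,5S)-5-hydroxy-3-methyl-6-[(4R)-2,2,4-trimethyl-1,3-dioxolan-4-yl]hex-2-en-1-yl]oxy}-8-methoxy-2H-chromen-2-one | COc1c(OC/C=C(\C)C[C@H](O)C[C@]2(C)COC(C)(C)O2)ccc2ccc(=O)oc12 | intermediate
15 | 7-{[(2E,5S,7R)-5,7,8-trihydroxy-3,7-dimethyloct-2-en-1-yl]oxy}-8-methoxy-2H-chromen-2-one | COc1c(OC/C=C(\C)C[C@H](O)C[C@@](C)(O)CO)ccc2ccc(=O)oc12 | intermediate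
16 | hydroxy aldehyde: (2R,4S,6E)-2,4-dihydroxy-8-[(8-methoxy-2-oxo-2H-chromen-7-yl)oxy]-2,6-dimethyloct-6-enal | COc1c(OC/C=C(\C)C[C@H](O)C[C@@](C)(O)C=O)ccc2ccc(=O)oc12 | intermediate (not isolated)
17 | lactol: 7-{[(2E)-4-[(2S,4R)-4,5-dihydroxy-4-methyloxolan-2-yl]-3-methylbut-2-en-1-yl]oxy}-8-methoxy-2H-chromen-2-one (anomeric mixture) | COc1c(OC/C=C(\C)C[C@H]2C[C@@](C)(O)C(O)O2)ccc2ccc(=O)oc12 | intermediate (not isolated)
18 | 7-{[(2E)-4-[(2S,4R)-4-hydroxy-4-methyl-5-oxooxolan-2-yl]-3-methylbut-2-en-1-yl]oxy}-8-methoxy-2H-chromen-2-one (lactone 3R,5S) | COc1c(OC/C=C(\C)C[C@H]2C[C@@](C)(O)C(=O)O2)ccc2ccc(=O)oc12 | target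

**Step count**

Total steps: 8. Longest linear sequence: 8 steps (1 → 18).

**Steps most likely to fail**

Step 5. The alkenyl group may transfer incompletely from the alanate to solid paraformaldehyde, with protonolysis to the 1,1-disubstituted alkene. A sluggish carbometalation of the alkoxide-bearing alkyne would also prolong contact of the acetonide with Me3Al and could erode the alkene geometry. The fallback separates the two C–C bond formations; it sets out from 7 and returns at 12. The carboalumination mixture is quenched with I2 (THF, −30 °C) instead of being converted to the alanate, to give the vinyl iodide (2S,4E)-5-iodo-4-methyl-1-[(4R)-2,2,4-trimethyl-1,3-dioxolan-4-yl]pent-4-en-2-ol F1. Palladium-catalysed methoxycarbonylation (PdCl2(PPh3)2, CO 1 atm, MeOH, Et3N, 60 °C) should then give methyl (2E,5S)-5-hydroxy-3-methyl-6-[(4R)-2,2,4-trimethyl-1,3-dioxolan-4-yl]hex-2-enoate F2; the E geometry keeps the acyl group away from the free hydroxyl. Reduction with iBu2AlH (CH2Cl2, −78 °C) gives 12.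

Step 4. Catalyst control over the facial selectivity may be insufficient with an aliphatic, β-oxygenated aldehyde, giving an epimeric mixture at C5. The fallback replaces catalyst control by separation and inversion; it sets out from 4 and returns at 7. Barbier propargylation (Zn dust, propargyl bromide, THF/sat. aq. NH4Cl, 0 °C) would give 7 together with its epimer (2R)-1-[(4R)-2,2,4-trimethyl-1,3-dioxolan-4-yl]pent-4-yn-2-ol F3, to be separated by chromatography. F3 is inverted by a Mitsunobu reaction (4-nitrobenzoic acid, PPh3, DIAD, THF) to (2S)-1-[(4R)-2,2,4-trimethyl-1,3-dioxolan-4-yl]pent-4-yn-2-yl 4-nitrobenzoate F4, and methanolysis (K2CO3, MeOH, rt) gives 7.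

Step 8. PhI(OAc)2 may cleave the primary/tertiary 1,2-diol or the α-hydroxy aldehyde by a glycol-type C–C scission, or the C5 hydroxyl may be oxidised before the lactol closes. The fallback removes the hypervalent iodine oxidant and goes through the carboxylic acid instead of the lactol; it sets out from 15 and returns at 18. Chlorite oxidation under nitroxyl catalysis (TEMPO cat., NaOCl cat., NaClO2, MeCN/phosphate buffer pH 6.7, 35 °C) should give (2R,4S,6E)-2,4-dihydroxy-8-[(8-methoxy-2-oxo-2H-chromen-7-yl)oxy]-2,6-dimethyloct-6-enoic acid F5. This γ-hydroxy acid closes to 18 on acidification to pH 3, or with catalytic p-TsOH in toluene.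

**Further compounds**

F1 | step 5 | (2S,4E)-5-iodo-4-methyl-1-[(4R)-2,2,4-trimethyl-1,3-dioxolan-4-yl]pent-4-en-2-ol | I/C=C(\C)C[C@H](O)C[C@]1(C)COC(C)(C)O1
F2 | step 5 | methyl (2E,5S)-5-hydroxy-3-methyl-6-[(4R)-2,2,4-trimethyl-1,3-dioxolan-4-yl]hex-2-enoate | COC(=O)/C=C(\C)C[C@H](O)C[C@]1(C)COC(C)(C)O1
F3 | step 4 | (2R)-1-[(4R)-2,2,4-trimethyl-1,3-dioxolan-4-yl]pent-4-yn-2-ol | C#CC[C@@H](O)C[C@]1(C)COC(C)(C)O1
F4 | step 4 | (2S)-1-[(4R)-2,2,4-trimethyl-1,3-dioxolan-4-yl]pent-4-yn-2-yl 4-nitrobenzoate | C#CC[C@H](OC(=O)c1ccc(cc1)[N+](=O)[O-])C[C@]1(C)COC(C)(C)O1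
F5 | step 8 | (2R,4S,6E)-2,4-dihydroxy-8-[(8-methoxy-2-oxo-2H-chromen-7-yl)oxy]-2,6-dimethyloct-6-enoic acid | COc1c(OC/C=C(\C)C[C@H](O)C[C@@](C)(O)C(=O)O)ccc2ccc(=O)oc12
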